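**Retrosynthetic overview**

1. The hydroperoxide is placed last by a singlet-oxygen ene reaction on the 4-methylpent-3-enyl side chain of acetoxycrenulide; acetate, butenolide C=C (selenoxide elimination), cyclopropane (hydroxyl-directed Simmons–Smith) and ring alcohol (ketone reduction) come just before.
2. The eight-membered carbocycle comes from a six-membered ring: Claisen ring expansion of a 2-methylene-6-[(E)-propenyl]tetrahydropyran, a temporary ring that also fixes the ring CH beside the side chain by equilibration and passes its carbinol configuration on to the ring CH(CH3).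
3. Key disconnection: the bond between the side-chain CH(CH3) and the CH2 next to it, formed by copper-catalysed asymmetric conjugate addition of a 4-methylpent-3-enyl Grignard reagent to a crotonic thioester; in the same flask the enolate adds to (5S)-menthyloxybutenolide and the lactone enolate to crotonaldehyde (four components, three C–C bonds, five stereocentres).
4. Enabling feature: the acetoxy-bearing ring carbon, the ring CH next to it and the exocyclic CH(CH3) with its methyl group are a latent but-2-enoyl unit, and this ring CH sits on the β-carbon of the butenolide ring, whose α-carbon carries the cyclopropane CH; acetoxy carbon and lactone carbonyl are therefore 1,5-related, so each enolate of the cascade is the nucleophile for the next bond.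
5. Order of rings: γ-lactone (bought in the butenolide) → tetrahydropyran template (steps 3 to 5) → cyclooctene (step 6) → cyclopropane (step 8) → butenolide double bond (step 11).

Key step: step 2

Remark: the (5S)-(d-menthyloxy)butenolide of step 2 (acetal of 5-hydroxyfuran-2(5H)-one with (+)-menthol) is taken as purchasable like its mirror image, and the ene reaction of step 14 is accepted to give a regioisomer that is separated.

**Step 1**
Reactants: 1 (E)-but-2-enoic acid; 2 ethanethiol
Product: 3 S-ethyl (E)-but-2-enethioate
Conditions: DCC, DMAP (cat.), CH2Cl2, 0 °C to rt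
Reagents that add atoms: none
Why: Steglich-type thioesterification through the O-acylisourea should give the enethioate acceptor with the E geometry kept and no stereocentre formed.

**Step 2**
Reactants: 3 S-ethyl (E)-but-2-enethioate; 4 5-bromo-2-methylpent-2-ene; 5 (5S)-5-(d-menthyloxy)furan-2(5H)-one; 6 (E)-but-2-enal
Product: 10 hydroxy thioester lactone (four-component adduct; full name in the list), via Grignard reagent 7 (not isolated), via magnesium thioester enolate 8 (not isolated), via magnesium lactone enolate 9 (not isolated)
Conditions: 4, Mg, Et2O, rt (gives 7, 1.0 equiv); CuBr·SMe2 (5 mol%), (R)-1-[(SP)-2-(diphenylphosphino)ferrocenyl]ethyldicyclohexylphosphine (Josiphos, 6 mol%), 3 (1.1 equiv), t-BuOMe, −75 °C, slow addition of 7; then 5 (0.9 equiv) in THF, −75 to −40 °C; then 6 (1.5 equiv), −78 °C; sat. aq. NH4Cl at −78 °C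
Reagents that add atoms: none
Why: The copper–Josiphos catalyst transfers the 4-methylpent-3-enyl group of 7 to the β-carbon of s-cis 3, which forms the bond between the side-chain CH2 and the future CH(CH3) and leaves the Z-magnesium enolate 8; 8 adds to the β-carbon of 5 (Michael addition) and the lactone enolate 9 adds to the carbonyl group of 6 through a closed six-membered chair transition state. The closest known reaction types are the copper/Josiphos-catalysed asymmetric conjugate addition of Grignard reagents to α,β-unsaturated thioesters with trapping of the magnesium enolate by a second electrophile, and the tandem Michael–aldol reaction on 5-menthyloxyfuranones. No ring is closed. The CH(CH3) centre is set by the ligand (the enantiomer is used that sends the alkyl group to the Si face of C3 of 3; both are sold), the butenolide β-carbon by the acetal (attack anti to the menthyloxy group), the lactone α-carbon by this new neighbour (the aldehyde enters trans to it), the carbinol carbon by the chair transition state of the E(O)-configured lactone enolate (anti aldol), and the thioester α-carbon by the synclinal open transition state of the Michael step. The step needs chemoselectivity in the order of events: 7 is the limiting reagent so that none is left for 5 or 6, the soft thioester enolate adds 1,4 to 5 whereas the hard lactone enolate adds 1,2 to 6 at −78 °C, and the cold quench keeps the magnesium alkoxide from acylating itself on the thioester.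

**Step 3**
Reactants: 10 hydroxy thioester lactone
Product: 12 bicyclic lactol (both anomers), via hydroxy aldehyde 11 (not isolated)
Conditions: Et3SiH, Pd/CaCO3 (5% Pd, poisoned with Pb(OAc)2), acetone, rt; filtration; then DBU (0.2 equiv), toluene, rt
Reagents that add atoms: none
Why: Fukuyama reduction should convert only the thioester into the aldehyde, which closes with the δ-hydroxyl group to the six-membered lactol, and DBU equilibrates the carbon next to the masked aldehyde through the open form so that the branched side chain rests equatorial (trans to the lactone carbon on the neighbouring ring atom), which corrects any epimer carried over from step 2.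

**Step 4**
Reactants: 12 bicyclic lactol
Product: 13 vinyl allylic alcohol (diene alcohol lactone)
Conditions: Ph3PCH3Br, n-BuLi, THF, 0 °C; then 12, −78 to 0 °C
Reagents that add atoms: methyltriphenylphosphonium bromide C[P+](c1ccccc1)(c1ccccc1)c1ccccc1.[Br-]
Why: Wittig methylenation of the hydroxy aldehyde in equilibrium with the lactol should give the vinyl group and free the allylic hydroxyl group without touching the lactone, with no stereocentre changed.

**Step 5**
Reactants: 13 vinyl allylic alcohol
Product: 14 2-(phenylselanylmethyl)tetrahydropyran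
Conditions: N-(phenylseleno)phthalimide, camphorsulfonic acid (cat.), CH2Cl2, −20 °C to rt
Reagents that add atoms: N-(phenylseleno)phthalimide O=C1c2ccccc2C(=O)N1[Se]c1ccccc1
Why: Selenoetherification: the seleniranium ion of the vinyl group is opened 6-exo by the hydroxyl group at the internal carbon (Markovnikov) through a chair with the CH2SePh group equatorial, while addition to the other two olefins is reversible because no external nucleophile is present.

**Step 6**
Reactants: 14 2-(phenylselanylmethyl)tetrahydropyran
Product: 17 (Z)-cyclooct-4-enone fused to the menthyloxy lactone, via selenoxide 15 (not isolated), via enol ether 16 (not isolated)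
Conditions: mCPBA (1.0 equiv), toluene, −40 °C; then (i-Pr)2NEt (4 equiv), sealed tube, 190 °C
Reagents that add atoms: none
Why: Selenoxide syn-elimination toward the only β-hydrogen should give the 2-methylenetetrahydropyran 16, whose Claisen rearrangement through a twin-chair (bicyclo[3.3.1]-like) transition state, with the propenyl group axial and its methyl group equatorial, expands the six-membered ring to the (Z)-cyclooct-4-enone and transfers the carbinol configuration to the new ring CH(CH3).

**Step 7**
Reactants: 17 cyclooctenone
Product: 18 cyclooctenol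
Conditions: Li[HB(s-Bu)3], THF, −78 °C; then H2O
Reagents that add atoms: none
Why: The bulky hydride should attack the ketone from the ring face opposite to the neighbouring sec-alkyl branch, giving the alcohol cis to that branch, and leave the lactone untouched at −78 °C.

**Step 8**
Reactants: 18 cyclooctenol
Product: 19 cyclopropane alcohol
Conditions: Et2Zn, CH2I2, CH2Cl2, 0 °C
Reagents that add atoms: diiodomethane ICI
Why: Hydroxyl-directed Simmons–Smith cyclopropanation: the zinc alkoxide delivers the carbenoid across the ring to the olefin face syn to the hydroxyl group and anti to the allylic methyl group, and the undirected trisubstituted side-chain olefin reacts much more slowly.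

**Step 9**
Reactants: 19 cyclopropane alcohol
Product: 20 triethylsilyl ether
Conditions: Et3SiOTf, 2,6-lutidine, CH2Cl2, −78 to 0 °C
Reagents that add atoms: triethylsilyl trifluoromethanesulfonate CC[Si](CC)(CC)OS(=O)(=O)C(F)(F)F
Why: Silylation of the hindered secondary alcohol with the silyl triflate protects it from the strong base of step 10.

**Step 10**
Reactants: 20 triethylsilyl ether
Product: 21 α-phenylselanyl lactone
Conditions: LiN(i-Pr)2, THF, −78 °C; then PhSeBr, −78 °C
Reagents that add atoms: phenylselenenyl bromide Br[Se]c1ccccc1
Why: Lithium enolate formation at the only acidic CH (the lactone α-carbon) and selenenylation on the convex face should place selenium cis to the hydrogen on the neighbouring ring-fusion carbon, as the syn-elimination of step 11 requires.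

**Step 11**
Reactants: 21 α-phenylselanyl lactone
Product: 23 menthyloxybutenolide silyl ether, via selenoxide 22 (not isolated)
Conditions: mCPBA (1.0 equiv), CH2Cl2, −78 °C; then (i-Pr)2NH, −78 °C to rt
Reagents that add atoms: none
Why: Selenoxide syn-elimination toward the ring-fusion hydrogen (elimination toward the cyclopropane CH would give a strained alkylidenecyclopropane) should give the tetrasubstituted butenolide double bond, and one equivalent of peracid at −78 °C spares the side-chain olefin.

**Step 12**
Reactants: 23 menthyloxybutenolide silyl ether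
Product: 26 hydroxy butenolide (deacetyl acetoxycrenulide), via formyl carboxylate 24 (not isolated), via hydroxymethyl carboxylate 25 (not isolated)
Conditions: KOH, NaBH4, EtOH/H2O, 0 °C to rt; then 2 M HCl to pH 1, THF, rt
Reagents that add atoms: potassium hydroxide [K+].[OH-] (one carboxylate oxygen of 24 comes from hydroxide and can remain in the lactone carbonyl)
Why: Hydroxide opens the 5-alkoxybutenolide (a pseudo ester) to the formyl carboxylate with loss of menthol, NaBH4 reduces the aldehyde, and acidification closes the cis-hydroxy acid to the butenolide and cleaves the silyl ether, which is the known reductive removal of a menthyloxy auxiliary.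

**Step 13**
Reactants: 26 hydroxy butenolide
Product: 27 acetoxycrenulide
Conditions: Ac2O, DMAP (cat.), pyridine, CH2Cl2, rt
Reagents that add atoms: acetic anhydride CC(=O)OC(C)=O
Why: Acylation of the secondary alcohol under nucleophilic catalysis should give the acetate with retention of configuration.

**Step 14**
Reactants: 27 acetoxycrenulide
Product: 28 CNP0205234.1
Conditions: O2, 5,10,15,20-tetraphenylporphyrin (cat.), visible light, CH2Cl2, 0 °C
Reagents that add atoms: dioxygen O=O
Why: Schenck ene reaction of singlet oxygen with the trisubstituted olefin: abstraction of a hydrogen from the allylic CH2 places the hydroperoxy group on the tertiary carbon and moves the double bond into the (E)-disubstituted position, the regioisomer from abstraction at the cis-methyl group is expected alongside and is removed by chromatography, and the electron-poor butenolide does not react.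

**Compound list**

1 | (E)-but-2-enoic acid (crotonic acid) | C/C=C/C(=O)O | starting material
2 | ethanethiol | CCS | starting material
3 | S-ethyl (E)-but-2-enethioate | C/C=C/C(=O)SCC | intermediate
4 | 5-bromo-2-methylpent-2-ene | CC(C)=CCCBr | starting material
5 | (5S)-5-{[(1S,2R,5S)-2-isopropyl-5-methylcyclohexyl]oxy}furan-2(5H)-one | O=C1C=C[C@@H](O[C@H]2C[C@@H](C)CC[C@@H]2C(C)C)O1 | starting material
6 | (E)-but-2-enal (crotonaldehyde) | C/C=C/C=O | starting material
7 | 4-methylpent-3-enylmagnesium bromide | CC(C)=CCC[Mg]Br | intermediate
8 | bromomagnesium (Z)-enolate of S-ethyl (3R)-3,7-dimethyloct-6-enethioate | CCS/C(O[Mg]Br)=C/[C@H](C)CCC=C(C)C | intermediate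
9 | bromomagnesium lactone enolate of the 1,4-adduct of 8 and 5 (thioester α-carbon bonded to the lactone β-carbon, trans to the menthyloxy group) | CCSC(=O)[C@@H]([C@H](C)CCC=C(C)C)[C@@H]1[C@@H](O[C@H]2C[C@@H](C)CC[C@@H]2C(C)C)OC(O[Mg]Br)=C1 | intermediate
10 | S-ethyl (2S,3R)-2-[(2S,3R,4R)-4-[(1R,2E)-1-hydroxybut-2-enyl]-2-{[(1S,2R,5S)-2-isopropyl-5-methylcyclohexyl]oxy}-5-oxotetrahydrofuran-3-yl]-3,7-dimethyloct-6-enethioate | CCSC(=O)[C@@H]([C@H](C)CCC=C(C)C)[C@@H]1[C@@H](O[C@H]2C[C@@H](C)CC[C@@H]2C(C)C)OC(=O)[C@H]1[C@H](O)/C=C/C | intermediate
11 | aldehyde corresponding to 10 (COSEt replaced by CHO, all centres as in 10) | O=C[C@@H]([C@H](C)CCC=C(C)C)[C@@H]1[C@@H](O[C@H]2C[C@@H](C)CC[C@@H]2C(C)C)OC(=O)[C@H]1[C@H](O)/C=C/C | intermediate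
12 | lactol of 11 (both anomers): 2-hydroxytetrahydropyran with equatorial 3-[(2R)-6-methylhept-5-en-2-yl], a 4,5-trans-fused γ-lactone (acetal carbon with d-menthyloxy on C4, carbonyl on C5) and axial 6-[(E)-prop-1-enyl] | OC1O[C@H](/C=C/C)[C@@H]2C(=O)O[C@H](O[C@H]3C[C@@H](C)CC[C@@H]3C(C)C)[C@H]2[C@@H]1[C@H](C)CCC=C(C)C | intermediate
13 | lactone of 10 in which the thioester is replaced by a vinyl group: 3-[(3S,4R)-4,8-dimethylnona-1,7-dien-3-yl]-4-[(1R,2E)-1-hydroxybut-2-enyl]-5-(d-menthyloxy)dihydrofuran-2-one, ring centres as in 10 | C=C[C@@H]([C@H](C)CCC=C(C)C)[C@@H]1[C@@H](O[C@H]2C[C@@H](C)CC[C@@H]2C(C)C)OC(=O)[C@H]1[C@H](O)/C=C/C | intermediate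
14 | tetrahydropyran of 12 with equatorial CH2SePh in place of the anomeric OH | c1ccccc1[Se]C[C@H]1O[C@H](/C=C/C)[C@@H]2C(=O)O[C@H](O[C@H]3C[C@@H](C)CC[C@@H]3C(C)C)[C@H]2[C@@H]1[C@H](C)CCC=C(C)C | intermediate
15 | selenoxide of 14 (both configurations at selenium) | O=[Se](c1ccccc1)C[C@H]1O[C@H](/C=C/C)[C@@H]2C(=O)O[C@H](O[C@H]3C[C@@H](C)CC[C@@H]3C(C)C)[C@H]2[C@@H]1[C@H](C)CCC=C(C)C | intermediate
16 | 2-methylene-6-[(E)-prop-1-enyl]tetrahydropyran (exocyclic enol ether of the ring of 14) | C=C1O[C@H](/C=C/C)[C@@H]2C(=O)O[C@H](O[C@H]3C[C@@H](C)CC[C@@H]3C(C)C)[C@H]2[C@@H]1[C@H](C)CCC=C(C)C | intermediate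
17 | (Z)-cyclooct-4-enone: 3-methyl, 8-[(2R)-6-methylhept-5-en-2-yl], trans-fused γ-lactone on C6–C7 (carbonyl on C6, d-menthyloxy acetal carbon on C7) | O=C1C[C@@H](C)/C=C\[C@@H]2C(=O)O[C@H](O[C@H]3C[C@@H](C)CC[C@@H]3C(C)C)[C@H]2[C@@H]1[C@H](C)CCC=C(C)C | intermediate
18 | alcohol of 17, hydroxyl cis to the neighbouring side chain | O[C@@H]1C[C@@H](C)/C=C\[C@@H]2C(=O)O[C@H](O[C@H]3C[C@@H](C)CC[C@@H]3C(C)C)[C@H]2[C@@H]1[C@H](C)CCC=C(C)C | intermediate
19 | cyclopropane of 18: bicyclo[6.1.0]nonanol, CH2 cis to the hydroxyl group and trans to the ring methyl group | O[C@@H]1C[C@@H](C)[C@@H]2C[C@@H]2[C@@H]3C(=O)O[C@H](O[C@H]4C[C@@H](C)CC[C@@H]4C(C)C)[C@H]3[C@@H]1[C@H](C)CCC=C(C)C | intermediate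
20 | triethylsilyl ether of 19 | CC[Si](CC)(CC)O[C@@H]1C[C@@H](C)[C@@H]2C[C@@H]2[C@@H]3C(=O)O[C@H](O[C@H]4C[C@@H](C)CC[C@@H]4C(C)C)[C@H]3[C@@H]1[C@H](C)CCC=C(C)C | intermediate
21 | 20 with SePh on the lactone α-carbon, cis to the hydrogen of the neighbouring ring-fusion carbon | CC[Si](CC)(CC)O[C@@H]1C[C@@H](C)[C@@H]2C[C@@H]2[C@@]3([Se]c4ccccc4)C(=O)O[C@H](O[C@H]4C[C@@H](C)CC[C@@H]4C(C)C)[C@H]3[C@@H]1[C@H](C)CCC=C(C)C | intermediate
22 | selenoxide of 21 | CC[Si](CC)(CC)O[C@@H]1C[C@@H](C)[C@@H]2C[C@@H]2[C@@]3([Se](=O)c4ccccc4)C(=O)O[C@H](O[C@H]4C[C@@H](C)CC[C@@H]4C(C)C)[C@H]3[C@@H]1[C@H](C)CCC=C(C)C | intermediate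
23 | triethylsilyl ether of deacetyl acetoxycrenulide carrying the d-menthyloxy group on the butenolide CH–O carbon (S) | CC[Si](CC)(CC)O[C@@H]1C[C@@H](C)[C@@H]2C[C@@H]2C2=C([C@@H](O[C@H]3C[C@@H](C)CC[C@@H]3C(C)C)OC2=O)[C@@H]1[C@H](C)CCC=C(C)C | intermediate
24 | potassium salt of the ring-opened (Z)-formyl carboxylic acid (cyclooctene with CO2K and CHO on the double bond) | CC[Si](CC)(CC)O[C@@H]1C[C@@H](C)[C@@H]2C[C@@H]2C(C(=O)[O-])=C(C=O)[C@@H]1[C@H](C)CCC=C(C)C.[K+] | intermediate
25 | potassium salt of the corresponding hydroxymethyl carboxylic acid | CC[Si](CC)(CC)O[C@@H]1C[C@@H](C)[C@@H]2C[C@@H]2C(C(=O)[O-])=C(CO)[C@@H]1[C@H](C)CCC=C(C)C.[K+] | intermediate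
26 | deacetyl acetoxycrenulide (hydroxy butenolide) | O[C@@H]1C[C@@H](C)[C@@H]2C[C@@H]2C2=C(COC2=O)[C@@H]1[C@H](C)CCC=C(C)C | intermediate
27 | acetoxycrenulide | CC(=O)O[C@@H]1C[C@@H](C)[C@@H]2C[C@@H]2C2=C(COC2=O)[C@@H]1[C@H](C)CCC=C(C)C | intermediate
28 | CNP0205234.1: acetoxycrenulide with the side chain as (2R,4E)-6-hydroperoxy-6-methylhept-4-en-2-yl | CC(=O)O[C@@H]1C[C@@H](C)[C@@H]2C[C@@H]2C2=C(COC2=O)[C@@H]1[C@H](C)C/C=C/C(C)(C)OO | target

**Step count and risks**

Total step count: 14. Longest linear sequence: 14 steps (1 or 2 → 3 → 10 → 12 → 13 → 14 → 17 → 18 → 19 → 20 → 21 → 23 → 26 → 27 → 28).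

Steps most likely to fail:

Step 2. The magnesium thioester enolate may add too slowly to the butenolide and instead undergo proton transfer or self-condensation, and the magnesium alkoxide of the aldol may acylate itself on the thioester before the quench. Fallback: starting from 3 and 4 (through 7), the same copper-catalysed conjugate addition is run with an aqueous quench to isolate S-ethyl (3R)-3,7-dimethyloct-6-enethioate F1. F1 is then deprotonated with LiN(i-Pr)2 in THF at −78 °C and taken through a stepwise lithium-enolate Michael addition to 5 and aldol addition to 6 with cold quench, which comes back to the route at 10.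

Step 6. The selenoxide may eliminate sluggishly toward the oxygen-bearing carbon, and the selenenic acid set free may add to the enol ether or the side-chain olefin at the temperature of the rearrangement. Fallback: starting from 13, iodoetherification (I2, NaHCO3, MeCN, 0 °C) gives the 2-(iodomethyl)tetrahydropyran F2. Dehydroiodination of F2 with DBU in toluene at 90 °C gives the enol ether 16 as an isolated, selenium-free compound, and heating 16 alone in toluene (sealed tube, 190 °C) comes back to the route at 17.

Step 14. Hydrogen abstraction from the cis-methyl group competes with abstraction from the allylic CH2 and lowers the share of the tertiary hydroperoxide. Fallback: starting from 27, Markovnikov hydroxyselenenylation of the side-chain olefin (N-(phenylseleno)phthalimide, H2O, camphorsulfonic acid, CH2Cl2) gives the β-hydroxy selenide F3. Oxidation of F3 with H2O2 and syn-elimination away from the hydrogen-free carbinol carbon gives the (E)-tertiary allylic alcohol F4. Acid-catalysed perhydrolysis of F4 (50% H2O2, cat. H2SO4, Et2O, 0 °C; capture of the allyl cation at its tertiary end) comes back to the route at 28.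

**Further compounds**

F1 | step 2 | S-ethyl (3R)-3,7-dimethyloct-6-enethioate | CCSC(=O)C[C@H](C)CCC=C(C)C
F2 | step 6 | 2-(iodomethyl)tetrahydropyran analogue of 14 (I in place of SePh) | IC[C@H]1O[C@H](/C=C/C)[C@@H]2C(=O)O[C@H](O[C@H]3C[C@@H](C)CC[C@@H]3C(C)C)[C@H]2[C@@H]1[C@H](C)CCC=C(C)C
F3 | step 14 | acetoxycrenulide with the side chain as (2R)-6-hydroxy-6-methyl-5-(phenylselanyl)heptan-2-yl (both configurations at the selenium-bearing carbon) | CC(=O)O[C@@H]1C[C@@H](C)[C@@H]2C[C@@H]2C2=C(COC2=O)[C@@H]1[C@H](C)CCC([Se]c1ccccc1)C(C)(C)O
F4 | step 14 | acetoxycrenulide with the side chain as (2R,4E)-6-hydroxy-6-methylhept-4-en-2-yl | CC(=O)O[C@@H]1C[C@@H](C)[C@@H]2C[C@@H]2C2=C(COC2=O)[C@@H]1[C@H](C)C/C=C/C(C)(C)O
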